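Its constants were drawn at random within sensible limits; what happens was integrated by code.

Each charged catalyst had about 1670 substrates to carry through its round, so I reckoned by counting turnovers.

| flask | substrate | reagent | free catalyst | time |
|---|---|---|---|---|
| south | 0.20 mM | 0.240 mM | 0.12 µM | 1.0 min |
| south-west | 0.20 mM | 0.480 mM | 0.12 µM | 1.0 min |

    free catalyst + open intermediate ⇌ catalyst intermediate (K1 = 16000 L mol⁻¹, k1 = 3.2 × 10⁵ L mol⁻¹ s⁻¹)
    2 free catalyst ⇌ resting dimer, settled at all times (K2 = 2.4 × 10⁷ L mol⁻¹)
    reagent + catalyst intermediate → free catalyst + target (k3 = 3.6 × 10⁵ L mol⁻¹ s⁻¹)
    target → over-reaction product (k4 = 0.016 s⁻¹)
    substrate + free catalyst → free catalyst + open intermediate (k5 = 3.8 × 10⁶ L mol⁻¹ s⁻¹)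

- which of these there is most of at the end, counted by the substrate in it, south (over-reaction product / substrate / target / open intermediate)
- which of these there is most of at the end, counted by the substrate in it, south-west (over-reaction product / substrate / target / open intermediate)
- amount of the one of these that there is most of at the end, in percent of the substrate charged, south
- amount of the one of these that there is most of at the end, in percent of the substrate charged, south-west

- for a step with 2 of a species take k times the square, and two of it per event
- run time (south): 1.0 min

1. Substrate opened first, and open intermediate then drained by binding free catalyst and meeting reagent. With free catalyst balanced against resting dimer (the resting state), I treated this drain as pseudo-first-order. I therefore wanted one number, with the amount left as the exponential of its negative.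

2. An error in the binding rate constant or the time passed into that number at about its own size.

3. The dimer constant times the catalyst charged was 2.9, above 1, so an error in the catalyst charged entered by a little more than its square root, and an error in the dimer constant by a little less.

4. Reagent's constant and charge entered through one share, the part of catalyst intermediate going on to target. In south, reagent's rate of 86.4 s⁻¹ was faster than the 20.0 s⁻¹ falling back, which damped errors in them.

5. The opening constant entered through the lag. The over-reaction constant acted downstream of target, so it could not touch open intermediate.

6. Leaving catalyst intermediate aside for the moment and counting free catalyst plus twice resting dimer as the charge gave 0.0407 µM free catalyst and a lag of 6.47 s. The share was 81.2 % in south and 89.6 % in south-west.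

7. My south count was 0.565, the drain count: binding rate constant times share times free catalyst times the time after the lag. South-west's was 0.624.

8. That left 56.8 % open intermediate in south and 53.6 % in south-west, each more than everything formed from it. I took these as low estimates: my count left out catalyst intermediate's hold on the catalyst and reagent's fall, and each of these lowers the count.

The forecast named open intermediate in south and open intermediate in south-west, with 61 % (57 % to 65 %) and 56 % (52 % to 60 %), above my figures: “Open intermediate dominates in both.”

South ended at 61.6 % open intermediate and south-west at 55.9 %; my counts for the two flasks had stood below 1. At the end of south, free catalyst held 30.6 % of the catalyst charged, catalyst intermediate 15.3 % and resting dimer 54.0 %. The same flask as south with 0.480 µM of free catalyst charged gave by the same reckoning 0.0901 µM free, a count of 1.34 and 26.3 % left, and that flask held 31.9 % open intermediate.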